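C13–C20 with C15 ⇐ (S)-δ-decalactone; C11–C12 bond and both centres ⇐ Evans syn-aldol of imide 7 with 3,3-dimethoxypropanal; C7–C8 ⇐ vinyl Grignard on aldehyde 13.
Ring order: the hydroxy acetal 14 is closed to a temporary 2-methoxy-6-vinyltetrahydropyran 15 (step 8), which is contracted to the cyclopentane C8–C12, the only ring of the target, by forming C8–C9 (step 9).
C1–C6 ⇐ cross-metathesis of the ring vinyl group of 18 with methyl hept-6-enoate, then hydrogenation, C9 oxidation, C8 equilibration, desilylation and ester hydrolysis.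
Feature used: in the cyclopentanone ring C8–C12, C9 is the carbonyl carbon and C8 its epimerisable α-carbon next to C12, so the C8–C9 ring bond can be closed with no stereocontrol at either atom, while C11, C12 and C15 are fixed beforehand on an open chain.

Key step: step 9

Remarks: prostanoid numbering is used for positions (C1 acid, ring C8–C12, C15 carbinol); TBS = tert-butyldimethylsilyl. (S)-δ-Decalactone and 3,3-dimethoxypropanal are taken as catalogue compounds, the aldehyde being distilled just before use. Centres that are formed without control and reset later (C8, C9) are left open in the SMILES.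

Step 1
Reactants: 1 (S)-δ-decalactone
Product: 4 (5S)-5-(tert-butyldimethylsilyloxy)decanoic acid, via sodium (5S)-5-hydroxydecanoate 2 (not isolated), via bis-silylated hydroxy acid 3 (not isolated)
Conditions: NaOH, MeOH/H2O, rt, evaporate; TBSCl, imidazole, DMF, rt; K2CO3, MeOH/THF/H2O, rt; aq. citric acid to pH 4, 0 °C
Reagents that add atoms: sodium hydroxide [Na+].[OH-]; tert-butyldimethylsilyl chloride CC(C)(C)[Si](C)(C)Cl
Why: Lactone saponification followed by exhaustive silylation and selective carbonate cleavage of the labile silyl ester should give the silyloxy acid without any chance of relactonisation, and C15 is not touched.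

Step 2
Reactants: 4 (5S)-5-(tert-butyldimethylsilyloxy)decanoic acid; 5 (S)-4-benzyl-2-oxazolidinone
Product: 7 (4S)-4-benzyl-3-[(5S)-5-(tert-butyldimethylsilyloxy)decanoyl]-1,3-oxazolidin-2-one, via mixed pivalic anhydride 6 (not isolated)
Conditions: t-BuCOCl, Et3N, THF, −20 °C; then LiCl, 5, −20 °C → rt
Reagents that add atoms: none
Why: N-Acylation of the oxazolidinone through the mixed pivalic anhydride (LiCl/Et3N protocol) is a mild imide formation in which the nucleophile attacks the less hindered carbonyl of the anhydride.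

Step 3
Reactants: 7 (4S)-4-benzyl-3-[(5S)-5-(tert-butyldimethylsilyloxy)decanoyl]-1,3-oxazolidin-2-one; 8 3,3-dimethoxypropanal
Product: 10 (4S)-4-benzyl-3-[(2S,3R)-2-[(3S)-3-(tert-butyldimethylsilyloxy)octyl]-3-hydroxy-5,5-dimethoxypentanoyl]-1,3-oxazolidin-2-one, via Z-dibutylboron enolate 9 (not isolated)
Conditions: n-Bu2BOTf, i-Pr2NEt, CH2Cl2, 0 °C; 8, −78 → 0 °C; pH 7 buffer (KH2PO4/Na2HPO4), MeOH, 30% H2O2, 0 °C
Reagents that add atoms: none
Why: Evans syn-aldol, in which the Z-boron enolate reacts through a closed chair (Zimmerman–Traxler) transition state on the face away from the benzyl group of the (S)-auxiliary, so that C12 (2S) and C11 (3R) are set together in the syn arrangement that becomes the trans C11/C12 pair of the ring, while the weakly Lewis-acidic boron reagent should leave the dimethyl acetal intact at −78 °C.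

Step 4
Reactants: 10 (4S)-4-benzyl-3-[(2S,3R)-2-[(3S)-3-(tert-butyldimethylsilyloxy)octyl]-3-hydroxy-5,5-dimethoxypentanoyl]-1,3-oxazolidin-2-one
Product: 11 (2S,3R)-2-[(3S)-3-(tert-butyldimethylsilyloxy)octyl]-3-hydroxy-N,5,5-trimethoxy-N-methylpentanamide
Conditions: MeNH(OMe)·HCl, Me3Al, CH2Cl2, −20 → 0 °C; aq. potassium sodium tartrate
Reagents that add atoms: N,O-dimethylhydroxylamine hydrochloride CNOC.Cl
Why: Aluminium-amide transamination to the Weinreb amide is directed by the free C11 hydroxyl to the exocyclic carbonyl, releases the auxiliary and should not epimerise C12.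

Step 5
Reactants: 11 (2S,3R)-2-[(3S)-3-(tert-butyldimethylsilyloxy)octyl]-3-hydroxy-N,5,5-trimethoxy-N-methylpentanamide
Product: 12 (2S,3R)-3-(tert-butyldimethylsilyloxy)-2-[(3S)-3-(tert-butyldimethylsilyloxy)octyl]-N,5,5-trimethoxy-N-methylpentanamide
Conditions: TBSCl, imidazole, DMAP (cat.), DMF, rt
Reagents that add atoms: tert-butyldimethylsilyl chloride CC(C)(C)[Si](C)(C)Cl
Why: Silylation of the secondary alcohol under basic conditions free of Lewis acid protects C11 and spares the dimethyl acetal.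

Step 6
Reactants: 12 (2S,3R)-3-(tert-butyldimethylsilyloxy)-2-[(3S)-3-(tert-butyldimethylsilyloxy)octyl]-N,5,5-trimethoxy-N-methylpentanamide
Product: 13 (2S,3R)-3-(tert-butyldimethylsilyloxy)-2-[(3S)-3-(tert-butyldimethylsilyloxy)octyl]-5,5-dimethoxypentanal
Conditions: i-Bu2AlH, THF, −78 °C; aq. potassium sodium tartrate
Reagents that add atoms: none
Why: Hydride reduction of a Weinreb amide stops at the chelated hemiaminal, which should give the aldehyde on work-up without over-reduction and, at −78 °C, without epimerisation of C12 or reductive opening of the acetal.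

Step 7
Reactants: 13 (2S,3R)-3-(tert-butyldimethylsilyloxy)-2-[(3S)-3-(tert-butyldimethylsilyloxy)octyl]-5,5-dimethoxypentanal
Product: 14 (4R,5R)-5-(tert-butyldimethylsilyloxy)-4-[(3S)-3-(tert-butyldimethylsilyloxy)octyl]-7,7-dimethoxyhept-1-en-3-ol (both C3 epimers)
Conditions: CH2=CHMgBr, THF, −78 → −20 °C
Reagents that add atoms: vinylmagnesium bromide C=C[Mg]Br
Why: Grignard 1,2-addition to the aldehyde installs C7 and the C8 carbinol, whose configuration is allowed to be mixed because the C8–O bond is broken in step 9.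

Step 8
Reactants: 14 (4R,5R)-5-(tert-butyldimethylsilyloxy)-4-[(3S)-3-(tert-butyldimethylsilyloxy)octyl]-7,7-dimethoxyhept-1-en-3-ol
Product: 15 (4R,5R)-4-(tert-butyldimethylsilyloxy)-5-[(3S)-3-(tert-butyldimethylsilyloxy)octyl]-2-methoxy-6-vinyltetrahydropyran (C2/C6 isomer mixture; ring C4 and C5 substituents trans)
Conditions: PPTS (cat.), 4 Å molecular sieves, CH2Cl2, rt
Reagents that add atoms: none
Why: Acid-catalysed intramolecular transacetalisation, in which the C8 hydroxyl replaces one methoxy group of the 1,5-related acetal to close the six-membered mixed acetal, should proceed in an aprotic medium that spares both silyl ethers, and the anomeric centre C9 may form as a mixture.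

Step 9
Reactants: 15 (4R,5R)-4-(tert-butyldimethylsilyloxy)-5-[(3S)-3-(tert-butyldimethylsilyloxy)octyl]-2-methoxy-6-vinyltetrahydropyran
Product: 18 (3R,4R)-4-(tert-butyldimethylsilyloxy)-3-[(3S)-3-(tert-butyldimethylsilyloxy)octyl]-2-vinylcyclopentan-1-ol (C1/C2 isomers), via zirconacyclopropane 16 (not isolated), via allylzirconium hemiacetalate 17 (not isolated)
Conditions: Cp2ZrCl2, n-BuLi (2 equiv per Zr), THF, −78 °C; 15, −78 °C → rt; BF3·OEt2, 0 °C → rt; aq. NaHCO3
Reagents that add atoms: none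
Why: Cp2ZrCl2 and n-BuLi give dibutylzirconocene, which loses butane to Cp2Zr(1-butene), a source of divalent zirconium; exchange of butene for the vinyl group of 15 gives zirconacyclopropane 16, and β-elimination of the allylic ring oxygen from C8 opens the pyran to the allylzirconium 17, in which the metal also holds the C9 hemiacetal oxygen. BF3·OEt2 then removes methoxide from C9, and the γ-carbon C8 of the allylzirconium adds to the resulting oxocarbenium ion with allyl transposition, which forms the C8–C9 bond, restores the vinyl group and leaves the former ring oxygen as the C9 hydroxyl. The closest known reaction type is the zirconocene-mediated ring contraction of vinyl-substituted pyranoside acetals to 2-vinylcyclopentanols, an intramolecular allylmetal addition to an activated acetal. The cyclopentane C8–C12 closes in the 5-exo-trig mode onto the exocyclic C9=O+ unit. C8 and C9 are created under substrate control in a cyclic transition state that is expected to place the vinyl group trans to the C12 chain, but neither needs control because C9 becomes the ketone in step 12 and C8 is equilibrated in step 13. What the step needs is chemoselectivity, which the substrate secures: the ring oxygen is the only allylic leaving group, the acetal is the only group that BF3·OEt2 ionises, and C11, C12 and C15 carry only silyl ethers as spectators.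

Step 10
Reactants: 18 (3R,4R)-4-(tert-butyldimethylsilyloxy)-3-[(3S)-3-(tert-butyldimethylsilyloxy)octyl]-2-vinylcyclopentan-1-ol; 19 methyl hept-6-enoate
Product: 20 methyl 7-[(2R,3R)-3-(tert-butyldimethylsilyloxy)-2-[(3S)-3-(tert-butyldimethylsilyloxy)octyl]-5-hydroxycyclopentyl]hept-6-enoate (E/Z; ring C1/C5 isomers)
Conditions: second-generation Grubbs catalyst (H2IMes)(PCy3)Cl2Ru=CHPh (5 mol%), 19 (excess), CH2Cl2, 40 °C
Reagents that add atoms: none
Why: Olefin cross-metathesis between the monosubstituted ring vinyl group and an excess of the unhindered terminal olefin should attach C1–C6 with loss of ethylene, and the alkene geometry is of no account because the double bond is hydrogenated next.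

Step 11
Reactants: 20 methyl 7-[(2R,3R)-3-(tert-butyldimethylsilyloxy)-2-[(3S)-3-(tert-butyldimethylsilyloxy)octyl]-5-hydroxycyclopentyl]hept-6-enoate
Product: 21 methyl 7-[(2R,3R)-3-(tert-butyldimethylsilyloxy)-2-[(3S)-3-(tert-butyldimethylsilyloxy)octyl]-5-hydroxycyclopentyl]heptanoate (ring C1/C5 isomers)
Conditions: H2 (1 atm), 10% Pd/C, EtOAc, rt
Reagents that add atoms: none
Why: Heterogeneous catalytic hydrogenation saturates the disubstituted C6–C7 alkene, while silyl ethers, ester and alcohol are inert in ethyl acetate.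

Step 12
Reactants: 21 methyl 7-[(2R,3R)-3-(tert-butyldimethylsilyloxy)-2-[(3S)-3-(tert-butyldimethylsilyloxy)octyl]-5-hydroxycyclopentyl]heptanoate
Product: 22 methyl 7-[(2R,3R)-3-(tert-butyldimethylsilyloxy)-2-[(3S)-3-(tert-butyldimethylsilyloxy)octyl]-5-oxocyclopentyl]heptanoate (C8 epimers)
Conditions: Dess–Martin periodinane, pyridine, CH2Cl2, 0 °C → rt
Reagents that add atoms: none
Why: Dess–Martin oxidation of the only free hydroxyl removes the C9 stereocentre under buffered conditions that should not provoke β-elimination of the C11 silyloxy group.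

Step 13
Reactants: 22 methyl 7-[(2R,3R)-3-(tert-butyldimethylsilyloxy)-2-[(3S)-3-(tert-butyldimethylsilyloxy)octyl]-5-oxocyclopentyl]heptanoate
Product: 23 methyl 7-[(1R,2R,3R)-3-(tert-butyldimethylsilyloxy)-2-[(3S)-3-(tert-butyldimethylsilyloxy)octyl]-5-oxocyclopentyl]heptanoate
Conditions: KOAc, MeOH, rt
Reagents that add atoms: none
Why: Thermodynamic epimerisation through the C8–C9 enolate should place the C8 chain trans to the C12 chain, the more stable 2,3-trans cyclopentanone (C8 becomes R), and the weak acetate base limits E1cB loss of the C11 silyloxy group; any cis epimer left is separated and resubmitted.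

Step 14
Reactants: 23 methyl 7-[(1R,2R,3R)-3-(tert-butyldimethylsilyloxy)-2-[(3S)-3-(tert-butyldimethylsilyloxy)octyl]-5-oxocyclopentyl]heptanoate
Product: 24 methyl 7-[(1R,2R,3R)-3-hydroxy-2-[(3S)-3-hydroxyoctyl]-5-oxocyclopentyl]heptanoate
Conditions: HF·pyridine, pyridine, MeCN, 0 °C
Reagents that add atoms: none
Why: Fluoride-mediated desilylation with buffered HF cleaves both silyl ethers under conditions mild enough to avoid dehydration of the β-hydroxy cyclopentanone and epimerisation of C8.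

Step 15
Reactants: 24 methyl 7-[(1R,2R,3R)-3-hydroxy-2-[(3S)-3-hydroxyoctyl]-5-oxocyclopentyl]heptanoate
Product: 25 13,14-dihydro-PGE1, 7-[(1R,2R,3R)-3-hydroxy-2-[(3S)-3-hydroxyoctyl]-5-oxocyclopentyl]heptanoic acid
Conditions: pig liver esterase, pH 8 buffer (KH2PO4/Na2HPO4), acetone (cosolvent), 30 °C
Reagents that add atoms: water O
Why: Enzymatic ester hydrolysis near neutral pH should free the C1 acid without dehydration of the β-hydroxy ketone or loss of the C8 configuration.

Compound list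
1 | (S)-δ-decalactone, (6S)-6-pentyloxan-2-one | CCCCC[C@H]1CCCC(=O)O1 | starting material
2 | sodium (5S)-5-hydroxydecanoate (not isolated) | CCCCC[C@H](O)CCCC(=O)[O-].[Na+] | intermediate
3 | tert-butyldimethylsilyl (5S)-5-(tert-butyldimethylsilyloxy)decanoate (not isolated) | CCCCC[C@H](O[Si](C)(C)C(C)(C)C)CCCC(=O)O[Si](C)(C)C(C)(C)C | intermediate
4 | (5S)-5-(tert-butyldimethylsilyloxy)decanoic acid | CCCCC[C@H](O[Si](C)(C)C(C)(C)C)CCCC(=O)O | intermediate
5 | (S)-4-benzyl-2-oxazolidinone | O=C1N[C@@H](Cc2ccccc2)CO1 | starting material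
6 | (5S)-5-(tert-butyldimethylsilyloxy)decanoic pivalic anhydride (not isolated) | CCCCC[C@H](O[Si](C)(C)C(C)(C)C)CCCC(=O)OC(=O)C(C)(C)C | intermediate
7 | (4S)-4-benzyl-3-[(5S)-5-(tert-butyldimethylsilyloxy)decanoyl]-1,3-oxazolidin-2-one | CCCCC[C@H](O[Si](C)(C)C(C)(C)C)CCCC(=O)N1[C@@H](Cc2ccccc2)COC1=O | intermediate
8 | 3,3-dimethoxypropanal | COC(CC=O)OC | starting material
9 | Z-dibutylboron enolate of 7 (not isolated) | CCCCC[C@H](O[Si](C)(C)C(C)(C)C)CC/C=C(\OB(CCCC)CCCC)N1[C@@H](Cc2ccccc2)COC1=O | intermediate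
10 | (4S)-4-benzyl-3-[(2S,3R)-2-[(3S)-3-(tert-butyldimethylsilyloxy)octyl]-3-hydroxy-5,5-dimethoxypentanoyl]-1,3-oxazolidin-2-one | CCCCC[C@H](O[Si](C)(C)C(C)(C)C)CC[C@H](C(=O)N1[C@@H](Cc2ccccc2)COC1=O)[C@H](O)CC(OC)OC | intermediate
11 | (2S,3R)-2-[(3S)-3-(tert-butyldimethylsilyloxy)octyl]-3-hydroxy-N,5,5-trimethoxy-N-methylpentanamide | CCCCC[C@H](O[Si](C)(C)C(C)(C)C)CC[C@H](C(=O)N(C)OC)[C@H](O)CC(OC)OC | intermediate
12 | (2S,3R)-3-(tert-butyldimethylsilyloxy)-2-[(3S)-3-(tert-butyldimethylsilyloxy)octyl]-N,5,5-trimethoxy-N-methylpentanamide | CCCCC[C@H](O[Si](C)(C)C(C)(C)C)CC[C@H](C(=O)N(C)OC)[C@H](O[Si](C)(C)C(C)(C)C)CC(OC)OC | intermediate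
13 | (2S,3R)-3-(tert-butyldimethylsilyloxy)-2-[(3S)-3-(tert-butyldimethylsilyloxy)octyl]-5,5-dimethoxypentanal | CCCCC[C@H](O[Si](C)(C)C(C)(C)C)CC[C@H](C=O)[C@H](O[Si](C)(C)C(C)(C)C)CC(OC)OC | intermediate
14 | (4R,5R)-5-(tert-butyldimethylsilyloxy)-4-[(3S)-3-(tert-butyldimethylsilyloxy)octyl]-7,7-dimethoxyhept-1-en-3-ol (both C3 epimers) | CCCCC[C@H](O[Si](C)(C)C(C)(C)C)CC[C@H](C(O)C=C)[C@H](O[Si](C)(C)C(C)(C)C)CC(OC)OC | intermediate
15 | (4R,5R)-4-(tert-butyldimethylsilyloxy)-5-[(3S)-3-(tert-butyldimethylsilyloxy)octyl]-2-methoxy-6-vinyltetrahydropyran (isomer mixture at C2 and C6; key-step precursor) | CCCCC[C@H](O[Si](C)(C)C(C)(C)C)CC[C@H]1[C@H](O[Si](C)(C)C(C)(C)C)CC(OC)OC1C=C | intermediate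
16 | zirconacyclopropane from the vinyl group of 15 and zirconocene (not isolated) | CCCCC[C@H](O[Si](C)(C)C(C)(C)C)CC[C@H]1[C@H](O[Si](C)(C)C(C)(C)C)CC(OC)OC1C2C[Zr]2(C3C=CC=C3)C4C=CC=C4 | intermediate
17 | ring-opened allylzirconium hemiacetalate (not isolated) | CCCCC[C@H](O[Si](C)(C)C(C)(C)C)CC[C@H]1[C@H](O[Si](C)(C)C(C)(C)C)CC(OC)O[Zr](C2C=CC=C2)(C3C=CC=C3)CC=C1 | intermediate
18 | (3R,4R)-4-(tert-butyldimethylsilyloxy)-3-[(3S)-3-(tert-butyldimethylsilyloxy)octyl]-2-vinylcyclopentan-1-ol (isomers at C1 and C2; key-step product) | CCCCC[C@H](O[Si](C)(C)C(C)(C)C)CC[C@H]1[C@H](O[Si](C)(C)C(C)(C)C)CC(O)C1C=C | intermediate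
19 | methyl hept-6-enoate | C=CCCCCC(=O)OC | starting material
20 | methyl 7-[(2R,3R)-3-(tert-butyldimethylsilyloxy)-2-[(3S)-3-(tert-butyldimethylsilyloxy)octyl]-5-hydroxycyclopentyl]hept-6-enoate (E/Z; isomers at ring C1 and C5) | CCCCC[C@H](O[Si](C)(C)C(C)(C)C)CC[C@H]1[C@H](O[Si](C)(C)C(C)(C)C)CC(O)C1C=CCCCCC(=O)OC | intermediate
21 | methyl 7-[(2R,3R)-3-(tert-butyldimethylsilyloxy)-2-[(3S)-3-(tert-butyldimethylsilyloxy)octyl]-5-hydroxycyclopentyl]heptanoate (isomers at ring C1 and C5) | CCCCC[C@H](O[Si](C)(C)C(C)(C)C)CC[C@H]1[C@H](O[Si](C)(C)C(C)(C)C)CC(O)C1CCCCCCC(=O)OC | intermediate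
22 | methyl 7-[(2R,3R)-3-(tert-butyldimethylsilyloxy)-2-[(3S)-3-(tert-butyldimethylsilyloxy)octyl]-5-oxocyclopentyl]heptanoate (C8 epimers) | CCCCC[C@H](O[Si](C)(C)C(C)(C)C)CC[C@H]1[C@H](O[Si](C)(C)C(C)(C)C)CC(=O)C1CCCCCCC(=O)OC | intermediate
23 | methyl 7-[(1R,2R,3R)-3-(tert-butyldimethylsilyloxy)-2-[(3S)-3-(tert-butyldimethylsilyloxy)octyl]-5-oxocyclopentyl]heptanoate | CCCCC[C@H](O[Si](C)(C)C(C)(C)C)CC[C@H]1[C@H](O[Si](C)(C)C(C)(C)C)CC(=O)[C@@H]1CCCCCCC(=O)OC | intermediate
24 | methyl 7-[(1R,2R,3R)-3-hydroxy-2-[(3S)-3-hydroxyoctyl]-5-oxocyclopentyl]heptanoate | CCCCC[C@H](O)CC[C@H]1[C@H](O)CC(=O)[C@@H]1CCCCCCC(=O)OC | intermediate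
25 | 13,14-dihydro-PGE1, 7-[(1R,2R,3R)-3-hydroxy-2-[(3S)-3-hydroxyoctyl]-5-oxocyclopentyl]heptanoic acid | CCCCC[C@H](O)CC[C@H]1[C@H](O)CC(=O)[C@@H]1CCCCCCC(=O)O | target

Total step count: 15 steps. Longest linear sequence: 15 steps, from 1 to 25.

Steps most likely to fail

Step 9. The acetal may ionise or lose methanol by elimination before the allylzirconium is in place, or the allylzirconium may be protonated instead of adding to C9, so that the C8–C9 bond does not form; BF3·OEt2 may also strip the C11 silyl ether. The fallback sets out from 14 and makes the same bond by a known palladium-catalysed umpolung allylation. Acetylation of 14 (Ac2O, pyridine, DMAP, CH2Cl2) should give (4R,5R)-5-(tert-butyldimethylsilyloxy)-4-[(3S)-3-(tert-butyldimethylsilyloxy)octyl]-7,7-dimethoxyhept-1-en-3-yl acetate F1. Chemoselective unmasking of the dimethyl acetal (Et3SiOTf, 2,4,6-collidine, CH2Cl2, 0 °C, then H2O) should give (3R,4R)-5-acetoxy-3-(tert-butyldimethylsilyloxy)-4-[(3S)-3-(tert-butyldimethylsilyloxy)octyl]hept-6-enal F2, used crude. Pd(PPh3)4 (zerovalent palladium) and Et2Zn in THF at rt then convert the allylic acetate, through a π-allylpalladium complex, into an allylzinc that adds to the aldehyde and closes the cyclopentane; both acetate epimers converge, and the route is rejoined at 18.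

Step 3. The aldehyde may lose methanol by β-elimination, or its acetal may be opened by the boron Lewis acid, before the enolate traps it, leaving unreacted imide. The fallback sets out from 7 and uses commercial 3-(benzyloxy)propanal, which has no leaving group at C3, in the same boron aldol. This should give (4S)-4-benzyl-3-[(2S,3R)-5-(benzyloxy)-2-[(3S)-3-(tert-butyldimethylsilyloxy)octyl]-3-hydroxypentanoyl]-1,3-oxazolidin-2-one F3. Transamination as in step 4 gives (2S,3R)-5-(benzyloxy)-2-[(3S)-3-(tert-butyldimethylsilyloxy)octyl]-3-hydroxy-N-methoxy-N-methylpentanamide F4, and silylation as in step 5 gives (2S,3R)-5-(benzyloxy)-3-(tert-butyldimethylsilyloxy)-2-[(3S)-3-(tert-butyldimethylsilyloxy)octyl]-N-methoxy-N-methylpentanamide F5. Hydrogenolysis (H2, 10% Pd/C, EtOAc) gives the primary alcohol (2S,3R)-3-(tert-butyldimethylsilyloxy)-2-[(3S)-3-(tert-butyldimethylsilyloxy)octyl]-5-hydroxy-N-methoxy-N-methylpentanamide F6, and Dess–Martin oxidation gives (2S,3R)-3-(tert-butyldimethylsilyloxy)-2-[(3S)-3-(tert-butyldimethylsilyloxy)octyl]-N-methoxy-N-methyl-5-oxopentanamide F7. Acetalisation with HC(OMe)3 and catalytic PPTS in CH2Cl2/MeOH rejoins the route at 12.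

Step 10. Turnover at the ring vinyl group, which is flanked by two ring substituents, may be slow, so that self-metathesis of the ester partner and olefin migration take over. The fallback sets out from 18 and keeps the terminal vinyl carbon as C6. Hydroboration with 9-borabicyclo[3.3.1]nonane (2.2 equiv, THF, rt; the C9 hydroxyl is borinated in passing) should give the anti-Markovnikov borane 9-[2-[(2R,3R)-3-(tert-butyldimethylsilyloxy)-2-[(3S)-3-(tert-butyldimethylsilyloxy)octyl]-5-(9-borabicyclo[3.3.1]nonan-9-yloxy)cyclopentyl]ethyl]-9-borabicyclo[3.3.1]nonane F8. This is coupled in the same flask with methyl 5-bromopentanoate (Pd(OAc)2, PCy3, K3PO4·H2O, THF, rt; alkyl–alkyl Suzuki–Miyaura coupling), which forms C5–C6 and gives the saturated ester directly, so that step 11 is bypassed and the route is rejoined at 21.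

Further compounds
F1 | step 9 | (4R,5R)-5-(tert-butyldimethylsilyloxy)-4-[(3S)-3-(tert-butyldimethylsilyloxy)octyl]-7,7-dimethoxyhept-1-en-3-yl acetate (C3 epimers) | CCCCC[C@H](O[Si](C)(C)C(C)(C)C)CC[C@H](C(OC(C)=O)C=C)[C@H](O[Si](C)(C)C(C)(C)C)CC(OC)OC
F2 | step 9 | (3R,4R)-5-acetoxy-3-(tert-butyldimethylsilyloxy)-4-[(3S)-3-(tert-butyldimethylsilyloxy)octyl]hept-6-enal (C5 epimers) | CCCCC[C@H](O[Si](C)(C)C(C)(C)C)CC[C@H](C(OC(C)=O)C=C)[C@H](O[Si](C)(C)C(C)(C)C)CC=O
F3 | step 3 | (4S)-4-benzyl-3-[(2S,3R)-5-(benzyloxy)-2-[(3S)-3-(tert-butyldimethylsilyloxy)octyl]-3-hydroxypentanoyl]-1,3-oxazolidin-2-one | CCCCC[C@H](O[Si](C)(C)C(C)(C)C)CC[C@H](C(=O)N1[C@@H](Cc2ccccc2)COC1=O)[C@H](O)CCOCc1ccccc1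
F4 | step 3 | (2S,3R)-5-(benzyloxy)-2-[(3S)-3-(tert-butyldimethylsilyloxy)octyl]-3-hydroxy-N-methoxy-N-methylpentanamide | CCCCC[C@H](O[Si](C)(C)C(C)(C)C)CC[C@H](C(=O)N(C)OC)[C@H](O)CCOCc1ccccc1
F5 | step 3 | (2S,3R)-5-(benzyloxy)-3-(tert-butyldimethylsilyloxy)-2-[(3S)-3-(tert-butyldimethylsilyloxy)octyl]-N-methoxy-N-methylpentanamide | CCCCC[C@H](O[Si](C)(C)C(C)(C)C)CC[C@H](C(=O)N(C)OC)[C@H](O[Si](C)(C)C(C)(C)C)CCOCc1ccccc1
F6 | step 3 | (2S,3R)-3-(tert-butyldimethylsilyloxy)-2-[(3S)-3-(tert-butyldimethylsilyloxy)octyl]-5-hydroxy-N-methoxy-N-methylpentanamide | CCCCC[C@H](O[Si](C)(C)C(C)(C)C)CC[C@H](C(=O)N(C)OC)[C@H](O[Si](C)(C)C(C)(C)C)CCO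
F7 | step 3 | (2S,3R)-3-(tert-butyldimethylsilyloxy)-2-[(3S)-3-(tert-butyldimethylsilyloxy)octyl]-N-methoxy-N-methyl-5-oxopentanamide | CCCCC[C@H](O[Si](C)(C)C(C)(C)C)CC[C@H](C(=O)N(C)OC)[C@H](O[Si](C)(C)C(C)(C)C)CC=O
F8 | step 10 | 9-[2-[(2R,3R)-3-(tert-butyldimethylsilyloxy)-2-[(3S)-3-(tert-butyldimethylsilyloxy)octyl]-5-(9-borabicyclo[3.3.1]nonan-9-yloxy)cyclopentyl]ethyl]-9-borabicyclo[3.3.1]nonane (isomers at ring C1 and C5) | CCCCC[C@H](O[Si](C)(C)C(C)(C)C)CC[C@H]1[C@H](O[Si](C)(C)C(C)(C)C)CC(OB2C3CCCC2CCC3)C1CCB4C5CCCC4CCC5
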